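**Strategy.** The tetronic acid ring (O1, C2, C3, C4, C5) is read as a cyclised 2-(propanoyloxy)acrylate, so the route rests on forming the C3–C4 bond last. A Dieckmann condensation of the propanoate enolate onto the neighbouring methyl ester closes the five-membered ring in one operation. It carries the pre-set E geometry of the C5=C6 enol-ester double bond (C7 cis to C4, trans to O1) into the ring, where it could not be set reliably afterwards. The precursor is an open-chain methyl (E)-2-(propanoyloxy)enoate bearing the C7 (S) methyl centre, both trisubstituted E-alkenes and the C18 furyl ketone masked as a 1,3-dioxolane.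

Key step: step 18

**Remarks on the chemistry**
- Numbering: ring O1, C2 (lactone carbonyl), C3 (methyl-bearing), C4 (enol carbon), C5; chain C6 (ylidene CH) to C18 (ketone carbon).
- C18 passes through the ring closure as a 1,3-dioxolane, not as a dithioacetal. A thioacetal could only be removed at the end with thiophilic electrophiles or oxidants, which the free tetronic acid enol, the furan and the trisubstituted alkenes would not tolerate; the dioxolane falls to dilute oxalic acid. A dithiane serves only as a transient umpolung device for the C17–C18 bond.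
- Assumption: (2R)-3-bromo-2-methylpropan-1-ol, (4-bromobut-1-yn-1-yl)trimethylsilane and methyl 2-[bis(2,2,2-trifluoroethoxy)phosphoryl]acetate are bought. The bromo alcohol's silyl ether is otherwise reachable from methyl (R)-3-hydroxy-2-methylpropanoate by silylation, ester reduction and bromination.

**Route**

Step 1
Reactants: 1 (2R)-3-bromo-2-methylpropan-1-ol
Product: 2 tert-butyl{[(2R)-3-bromo-2-methylpropyl]oxy}diphenylsilane
Conditions: TBDPSCl, imidazole, CH2Cl2, 0 °C to rt
Reagents that add atoms: tert-butyl(chloro)diphenylsilane, CC(C)(C)[Si](Cl)(c1ccccc1)c1ccccc1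
Why: Imidazole-promoted silyl ether formation is selective for the primary hydroxyl and leaves the alkyl bromide alone; the future C7 centre comes from the chiral pool and is not touched.

Step 2
Reactants: 2 tert-butyl{[(2R)-3-bromo-2-methylpropyl]oxy}diphenylsilane; 3 (4-bromobut-1-yn-1-yl)trimethylsilane
Product: 5 tert-butyl{[(2S)-2-methyl-7-(trimethylsilyl)hept-6-yn-1-yl]oxy}diphenylsilane, via alkylmagnesium bromide 4 (not isolated)
Conditions: 3, Mg, THF, rt; then 2, Li2CuCl4 (cat.), NMP, THF, 0 °C to rt
Reagents that add atoms: none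
Why: Kochi–Tamura copper-catalysed alkyl–alkyl cross-coupling joins C8 to C9 at the primary bromide, the NMP additive compensating for the β-branch; the stereocentre is not at the reacting carbon and its descriptor changes to S only through CIP priorities.

Step 3
Reactants: 5 tert-butyl{[(2S)-2-methyl-7-(trimethylsilyl)hept-6-yn-1-yl]oxy}diphenylsilane
Product: 6 tert-butyl{[(2S)-2-methylhept-6-yn-1-yl]oxy}diphenylsilane
Conditions: K2CO3 (cat.), MeOH, rt
Reagents that add atoms: none
Why: Base-catalysed protodesilylation cleaves only the C(sp)–Si bond, the primary tert-butyldiphenylsilyl ether being stable to K2CO3 in methanol.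

Step 4
Reactants: 6 tert-butyl{[(2S)-2-methylhept-6-yn-1-yl]oxy}diphenylsilane
Product: 8 tert-butyl{[(2S,6E)-7-iodo-2,6-dimethylhept-6-en-1-yl]oxy}diphenylsilane, via alkenylalane 7 (not isolated)
Conditions: AlMe3, (C5H5)2ZrCl2 (cat.), CH2Cl2, 0 °C to rt; then I2, THF, −30 to 0 °C
Reagents that add atoms: trimethylaluminium, C[Al](C)C; iodine, II
Why: Negishi zirconium-catalysed carboalumination adds methyl and aluminium syn across the terminal alkyne with aluminium on the terminal carbon, and iodinolysis with retention should give the (E)-iodoalkene that fixes the C11=C12 geometry.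

Step 5
Reactants: 8 tert-butyl{[(2S,6E)-7-iodo-2,6-dimethylhept-6-en-1-yl]oxy}diphenylsilane; 3 (4-bromobut-1-yn-1-yl)trimethylsilane
Product: 10 tert-butyl{[(2S,6E)-2,6-dimethyl-11-(trimethylsilyl)undec-6-en-10-yn-1-yl]oxy}diphenylsilane, via alkylzinc bromide 9 (not isolated)
Conditions: 3, Zn dust (activated), LiCl, THF, 50 °C; then 8, Pd(PPh3)4 (cat.), THF, rt
Reagents that add atoms: none
Why: LiCl-assisted direct insertion of zinc into the primary alkyl bromide gives the homopropargylic zinc reagent, and its Negishi cross-coupling with the alkenyl iodide under zerovalent palladium catalysis forms C12–C13 with retention of alkene geometry, the silyl cap keeping the alkyne C–H out of the organometallic chemistry.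

Step 6
Reactants: 10 tert-butyl{[(2S,6E)-2,6-dimethyl-11-(trimethylsilyl)undec-6-en-10-yn-1-yl]oxy}diphenylsilane
Product: 11 tert-butyl{[(2S,6E)-2,6-dimethylundec-6-en-10-yn-1-yl]oxy}diphenylsilane
Conditions: K2CO3 (cat.), MeOH, rt
Reagents that add atoms: none
Why: Base-catalysed protodesilylation of the alkynylsilane as in step 3, with the silyl ether and the trisubstituted alkene inert.

Step 7
Reactants: 11 tert-butyl{[(2S,6E)-2,6-dimethylundec-6-en-10-yn-1-yl]oxy}diphenylsilane
Product: 14 (2E,6E,11S)-12-{[tert-butyl(diphenyl)silyl]oxy}-3,7,11-trimethyldodeca-2,6-dien-1-ol, via alkenylalane 12 (not isolated), via lithium alkenylaluminate 13 (not isolated)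
Conditions: AlMe3, (C5H5)2ZrCl2 (cat.), CH2Cl2, rt; evaporate, hexane; n-BuLi, THF, −78 to 0 °C; (CH2O)n, rt; 1 M HCl work-up
Reagents that add atoms: trimethylaluminium, C[Al](C)C; formaldehyde (as paraformaldehyde), C=O
Why: A second Negishi carboalumination sets the C15=C16 (E) alkene as in step 4, and conversion of the alkenylalane into the more nucleophilic aluminate lets it add to formaldehyde with retention, delivering C17 as an (E)-allylic alcohol.

Step 8
Reactants: 14 (2E,6E,11S)-12-{[tert-butyl(diphenyl)silyl]oxy}-3,7,11-trimethyldodeca-2,6-dien-1-ol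
Product: 15 {[(2S,6E,10E)-12-bromo-2,6,10-trimethyldodeca-6,10-dien-1-yl]oxy}(tert-butyl)diphenylsilane
Conditions: CBr4, PPh3, CH2Cl2, 0 °C
Reagents that add atoms: carbon tetrabromide, BrC(Br)(Br)Br
Why: Appel bromination converts the primary allylic alcohol through its alkoxyphosphonium salt by direct SN2 displacement at 0 °C, without allylic transposition or loss of alkene geometry.

Step 9
Reactants: 16 furan-3-carbaldehyde
Product: 17 2-(furan-3-yl)-1,3-dithiane
Conditions: HS(CH2)3SH, BF3·OEt2 (cat.), CH2Cl2, 0 °C to rt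
Reagents that add atoms: propane-1,3-dithiol, SCCCS
Why: Lewis-acid-catalysed dithioacetalisation of the aromatic aldehyde gives the acyl-anion equivalent for C18.

Step 10
Reactants: 17 2-(furan-3-yl)-1,3-dithiane; 15 {[(2S,6E,10E)-12-bromo-2,6,10-trimethyldodeca-6,10-dien-1-yl]oxy}(tert-butyl)diphenylsilane
Product: 19 tert-butyl({(2S,6E,10E)-12-[2-(furan-3-yl)-1,3-dithian-2-yl]-2,6,10-trimethyldodeca-6,10-dien-1-yl}oxy)diphenylsilane, via lithiated dithiane 18 (not isolated)
Conditions: 17, n-BuLi, THF, −78 to −30 °C; then 15, −78 to 0 °C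
Reagents that add atoms: none
Why: Corey–Seebach umpolung alkylation, in which the sulfur- and aryl-stabilised C2–H of the dithiane is far more acidic than any furan ring C–H and the soft anion attacks the primary allylic bromide at the bromine-bearing carbon, forming C17–C18 with the C15=C16 geometry intact.

Step 11
Reactants: 19 tert-butyl({(2S,6E,10E)-12-[2-(furan-3-yl)-1,3-dithian-2-yl]-2,6,10-trimethyldodeca-6,10-dien-1-yl}oxy)diphenylsilane
Product: 20 (3E,7E,12S)-13-{[tert-butyl(diphenyl)silyl]oxy}-1-(furan-3-yl)-4,8,12-trimethyltrideca-3,7-dien-1-one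
Conditions: MeI, CaCO3, MeCN/H2O, 45 °C
Reagents that add atoms: water, O
Why: S-Methylative hydrolysis of the dithioacetal under CaCO3 buffering is selective for sulfur (furan, alkenes and silyl ether are inert to MeI) and near-neutral, so the C15=C16 bond should stay out of conjugation with the new ketone.

Step 12
Reactants: 20 (3E,7E,12S)-13-{[tert-butyl(diphenyl)silyl]oxy}-1-(furan-3-yl)-4,8,12-trimethyltrideca-3,7-dien-1-one
Product: 21 tert-butyl({(2S,6E,10E)-12-[2-(furan-3-yl)-1,3-dioxolan-2-yl]-2,6,10-trimethyldodeca-6,10-dien-1-yl}oxy)diphenylsilane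
Conditions: TMSOCH2CH2OTMS, TMSOTf (cat.), CH2Cl2, −78 to −20 °C; pyridine quench
Reagents that add atoms: 1,2-bis(trimethylsilyloxy)ethane, C[Si](C)(C)OCCO[Si](C)(C)C
Why: Noyori ketalisation (TMSOTf-catalysed exchange with the bis-silyl ether of ethylene glycol under aprotic low-temperature conditions) converts ketones into dioxolanes without enolisation, so the β,γ-alkene should not migrate.

Step 13
Reactants: 21 tert-butyl({(2S,6E,10E)-12-[2-(furan-3-yl)-1,3-dioxolan-2-yl]-2,6,10-trimethyldodeca-6,10-dien-1-yl}oxy)diphenylsilane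
Product: 22 (2S,6E,10E)-12-[2-(furan-3-yl)-1,3-dioxolan-2-yl]-2,6,10-trimethyldodeca-6,10-dien-1-ol
Conditions: Bu4NF, THF, 0 °C to rt
Reagents that add atoms: none
Why: Fluoride-induced desilylation cleaves the Si–O bond and leaves ketal, furan and alkenes alone.

Step 14
Reactants: 22 (2S,6E,10E)-12-[2-(furan-3-yl)-1,3-dioxolan-2-yl]-2,6,10-trimethyldodeca-6,10-dien-1-ol
Product: 23 (2S,6E,10E)-12-[2-(furan-3-yl)-1,3-dioxolan-2-yl]-2,6,10-trimethyldodeca-6,10-dienal
Conditions: Dess–Martin periodinane, NaHCO3, CH2Cl2, 0 °C to rt; used at once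
Reagents that add atoms: none
Why: Dess–Martin oxidation under bicarbonate buffer gives the α-branched aldehyde without over-oxidation, acid exposure of the ketal or epimerisation at C7.

Step 15
Reactants: 24 methyl 2-[bis(2,2,2-trifluoroethoxy)phosphoryl]acetate
Product: 25 methyl 2-[bis(2,2,2-trifluoroethoxy)phosphoryl]-2-diazoacetate
Conditions: 4-acetamidobenzenesulfonyl azide, DBU, MeCN, 0 °C to rt
Reagents that add atoms: 4-acetamidobenzenesulfonyl azide, CC(=O)Nc1ccc(cc1)S(=O)(=O)N=[N+]=[N-]
Why: Regitz diazo transfer to the doubly activated methylene of the phosphonoacetate.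

Step 16
Reactants: 25 methyl 2-[bis(2,2,2-trifluoroethoxy)phosphoryl]-2-diazoacetate; 26 propanoic acid
Product: 27 methyl 2-[bis(2,2,2-trifluoroethoxy)phosphoryl]-2-(propanoyloxy)acetate (racemic)
Conditions: Rh2(OAc)4 (cat.), toluene, 80 °C, slow addition of 25
Reagents that add atoms: none
Why: Rhodium-carbenoid O–H insertion into the carboxylic acid places the propanoyloxy group on the phosphonate carbon under neutral conditions; the new centre is racemic and is destroyed in step 17.

Step 17
Reactants: 27 methyl 2-[bis(2,2,2-trifluoroethoxy)phosphoryl]-2-(propanoyloxy)acetate; 23 (2S,6E,10E)-12-[2-(furan-3-yl)-1,3-dioxolan-2-yl]-2,6,10-trimethyldodeca-6,10-dienal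
Product: 29 methyl (2E,4S,8E,12E)-14-[2-(furan-3-yl)-1,3-dioxolan-2-yl]-4,8,12-trimethyl-2-(propanoyloxy)tetradeca-2,8,12-trienoate, via potassium phosphonate carbanion 28 (not isolated)
Conditions: 27 (slight excess over base), KN(SiMe3)2, 18-crown-6, THF, −78 °C; then 23, −78 °C; NH4Cl quench at −78 °C
Reagents that add atoms: none
Why: Still–Gennari modification of the Horner–Wadsworth–Emmons olefination, in which the electron-poor bis(trifluoroethyl) phosphonate and the crown-ether-separated potassium ion make the kinetic adduct eliminate faster than it equilibrates, placing the aldehyde residue cis to the ester as with α-alkyl and α-halo phosphonoacetates, which here is the (2E) enol ester (C7 cis to C4); base is kept below the phosphonate so that no propanoate enolate forms, and −78 °C protects C7.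

Step 18
Reactants: 29 methyl (2E,4S,8E,12E)-14-[2-(furan-3-yl)-1,3-dioxolan-2-yl]-4,8,12-trimethyl-2-(propanoyloxy)tetradeca-2,8,12-trienoate
Product: 31 (5E)-5-{(2S,6E,10E)-12-[2-(furan-3-yl)-1,3-dioxolan-2-yl]-2,6,10-trimethyldodeca-6,10-dien-1-ylidene}-4-hydroxy-3-methylfuran-2(5H)-one, via lithium ester enolate 30 (not isolated)
Conditions: LiN(SiMe3)2 (2.5 equiv), THF, −78 °C, 29 added to the base, then to −40 °C; cold 0.5 M HCl to pH 3
Reagents that add atoms: none
Why: LiN(SiMe3)2 removes a propanoate α-hydrogen and the enolate carbon C3 adds to the adjacent methyl ester carbonyl C4; loss of methoxide and deprotonation by the second equivalent of base give the delocalised lithium tetronate, which makes the closure irreversible. The closest known reaction is the Dieckmann (intramolecular Claisen) cyclisation of 2-acyloxy acrylates to 5-arylidene tetronic acids, applied here to an alkylidene case. The single ring (O1–C2–C3–C4–C5) closes by 5-exo-trig attack on the ester carbonyl with both enolate carbons inside the forming ring (formally 5-enolendo-exo-trig), a mode that is strained for ketone enolates but is the established course of Dieckmann closures of α-acyloxy esters to tetronic acids. No stereocentre is created: C7 (S) and the C5=C6 geometry are carried over because the enol-ester double bond is not part of the reacting system. The step needs propanoate enolisation to win over abstraction of the vinylogous C7 hydrogen; allylic 1,3-strain against the cis ester holds C7–H in the plane of C5=C6, orthogonal to the π system, and inverse addition at −78 °C with excess base suppresses intermolecular Claisen reaction, ketene loss and methoxide attack on unreacted enol ester. The dioxolane leaves C17 non-acidic.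

Step 19
Reactants: 31 (5E)-5-{(2S,6E,10E)-12-[2-(furan-3-yl)-1,3-dioxolan-2-yl]-2,6,10-trimethyldodeca-6,10-dien-1-ylidene}-4-hydroxy-3-methylfuran-2(5H)-one
Product: 32 (5E)-5-[(2S,6E,10E)-13-(furan-3-yl)-2,6,10-trimethyl-13-oxotrideca-6,10-dien-1-ylidene]-4-hydroxy-3-methylfuran-2(5H)-one
Conditions: oxalic acid (aq.), THF, rt
Reagents that add atoms: water, O
Why: Acid-catalysed ketal hydrolysis runs through a furyl-stabilised oxocarbenium ion, and dilute oxalic acid, the standard reagent for freeing β,γ-unsaturated ketones without conjugation, should leave the tetronic acid, the furan and the E-ylidene untouched.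

**Compound list**

1 | (2R)-3-bromo-2-methylpropan-1-ol | OC[C@@H](C)CBr | starting material
2 | tert-butyl{[(2R)-3-bromo-2-methylpropyl]oxy}diphenylsilane | CC(C)(C)[Si](OC[C@@H](C)CBr)(c1ccccc1)c1ccccc1 | intermediate
3 | (4-bromobut-1-yn-1-yl)trimethylsilane | C[Si](C)(C)C#CCCBr | starting material
4 | bromo[4-(trimethylsilyl)but-3-yn-1-yl]magnesium | C[Si](C)(C)C#CCC[Mg]Br | intermediate (not isolated)
5 | tert-butyl{[(2S)-2-methyl-7-(trimethylsilyl)hept-6-yn-1-yl]oxy}diphenylsilane | CC(C)(C)[Si](OC[C@@H](C)CCCC#C[Si](C)(C)C)(c1ccccc1)c1ccccc1 | intermediate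
6 | tert-butyl{[(2S)-2-methylhept-6-yn-1-yl]oxy}diphenylsilane | CC(C)(C)[Si](OC[C@@H](C)CCCC#C)(c1ccccc1)c1ccccc1 | intermediate
7 | [(1E,6S)-7-{[tert-butyl(diphenyl)silyl]oxy}-2,6-dimethylhept-1-en-1-yl]dimethylalumane | CC(C)(C)[Si](OC[C@@H](C)CCC/C(C)=C/[Al](C)C)(c1ccccc1)c1ccccc1 | intermediate (not isolated)
8 | tert-butyl{[(2S,6E)-7-iodo-2,6-dimethylhept-6-en-1-yl]oxy}diphenylsilane | CC(C)(C)[Si](OC[C@@H](C)CCC/C(C)=C/I)(c1ccccc1)c1ccccc1 | intermediate
9 | bromo[4-(trimethylsilyl)but-3-yn-1-yl]zinc | C[Si](C)(C)C#CCC[Zn]Br | intermediate (not isolated)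
10 | tert-butyl{[(2S,6E)-2,6-dimethyl-11-(trimethylsilyl)undec-6-en-10-yn-1-yl]oxy}diphenylsilane | CC(C)(C)[Si](OC[C@@H](C)CCC/C(C)=C/CCC#C[Si](C)(C)C)(c1ccccc1)c1ccccc1 | intermediate
11 | tert-butyl{[(2S,6E)-2,6-dimethylundec-6-en-10-yn-1-yl]oxy}diphenylsilane | CC(C)(C)[Si](OC[C@@H](C)CCC/C(C)=C/CCC#C)(c1ccccc1)c1ccccc1 | intermediate
12 | [(1E,5E,10S)-11-{[tert-butyl(diphenyl)silyl]oxy}-2,6,10-trimethylundeca-1,5-dien-1-yl]dimethylalumane | CC(C)(C)[Si](OC[C@@H](C)CCC/C(C)=C/CC/C(C)=C/[Al](C)C)(c1ccccc1)c1ccccc1 | intermediate (not isolated)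
13 | lithium butyl[(1E,5E,10S)-11-{[tert-butyl(diphenyl)silyl]oxy}-2,6,10-trimethylundeca-1,5-dien-1-yl]dimethylaluminate | CC(C)(C)[Si](OC[C@@H](C)CCC/C(C)=C/CC/C(C)=C/[Al-](C)(C)CCCC)(c1ccccc1)c1ccccc1.[Li+] | intermediate (not isolated)
14 | (2E,6E,11S)-12-{[tert-butyl(diphenyl)silyl]oxy}-3,7,11-trimethyldodeca-2,6-dien-1-ol | CC(C)(C)[Si](OC[C@@H](C)CCC/C(C)=C/CC/C(C)=C/CO)(c1ccccc1)c1ccccc1 | intermediate
15 | {[(2S,6E,10E)-12-bromo-2,6,10-trimethyldodeca-6,10-dien-1-yl]oxy}(tert-butyl)diphenylsilane | CC(C)(C)[Si](OC[C@@H](C)CCC/C(C)=C/CC/C(C)=C/CBr)(c1ccccc1)c1ccccc1 | intermediate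
16 | furan-3-carbaldehyde | O=Cc1ccoc1 | starting material
17 | 2-(furan-3-yl)-1,3-dithiane | C1CSC(SC1)c1ccoc1 | intermediate
18 | [2-(furan-3-yl)-1,3-dithian-2-yl]lithium | [Li]C1(SCCCS1)c1ccoc1 | intermediate (not isolated)
19 | tert-butyl({(2S,6E,10E)-12-[2-(furan-3-yl)-1,3-dithian-2-yl]-2,6,10-trimethyldodeca-6,10-dien-1-yl}oxy)diphenylsilane | CC(C)(C)[Si](OC[C@@H](C)CCC/C(C)=C/CC/C(C)=C/CC1(SCCCS1)c1ccoc1)(c1ccccc1)c1ccccc1 | intermediate
20 | (3E,7E,12S)-13-{[tert-butyl(diphenyl)silyl]oxy}-1-(furan-3-yl)-4,8,12-trimethyltrideca-3,7-dien-1-one | CC(C)(C)[Si](OC[C@@H](C)CCC/C(C)=C/CC/C(C)=C/CC(=O)c1ccoc1)(c1ccccc1)c1ccccc1 | intermediate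
21 | tert-butyl({(2S,6E,10E)-12-[2-(furan-3-yl)-1,3-dioxolan-2-yl]-2,6,10-trimethyldodeca-6,10-dien-1-yl}oxy)diphenylsilane | CC(C)(C)[Si](OC[C@@H](C)CCC/C(C)=C/CC/C(C)=C/CC1(OCCO1)c1ccoc1)(c1ccccc1)c1ccccc1 | intermediate
22 | (2S,6E,10E)-12-[2-(furan-3-yl)-1,3-dioxolan-2-yl]-2,6,10-trimethyldodeca-6,10-dien-1-ol | OC[C@@H](C)CCC/C(C)=C/CC/C(C)=C/CC1(OCCO1)c1ccoc1 | intermediate
23 | (2S,6E,10E)-12-[2-(furan-3-yl)-1,3-dioxolan-2-yl]-2,6,10-trimethyldodeca-6,10-dienal | O=C[C@@H](C)CCC/C(C)=C/CC/C(C)=C/CC1(OCCO1)c1ccoc1 | intermediate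
24 | methyl 2-[bis(2,2,2-trifluoroethoxy)phosphoryl]acetate | COC(=O)CP(=O)(OCC(F)(F)F)OCC(F)(F)F | starting material
25 | methyl 2-[bis(2,2,2-trifluoroethoxy)phosphoryl]-2-diazoacetate | COC(=O)C(=[N+]=[N-])P(=O)(OCC(F)(F)F)OCC(F)(F)F | intermediate
26 | propanoic acid | CCC(=O)O | starting material
27 | methyl 2-[bis(2,2,2-trifluoroethoxy)phosphoryl]-2-(propanoyloxy)acetate (racemic) | CCC(=O)OC(C(=O)OC)P(=O)(OCC(F)(F)F)OCC(F)(F)F | intermediate
28 | potassium 1-[bis(2,2,2-trifluoroethoxy)phosphoryl]-2-methoxy-2-oxo-1-(propanoyloxy)ethan-1-ide | [K+].CCC(=O)O[C-](C(=O)OC)P(=O)(OCC(F)(F)F)OCC(F)(F)F | intermediate (not isolated)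
29 | methyl (2E,4S,8E,12E)-14-[2-(furan-3-yl)-1,3-dioxolan-2-yl]-4,8,12-trimethyl-2-(propanoyloxy)tetradeca-2,8,12-trienoate | CCC(=O)O/C(C(=O)OC)=C/[C@@H](C)CCC/C(C)=C/CC/C(C)=C/CC1(OCCO1)c1ccoc1 | intermediate
30 | lithium enolate of 29 at the propanoate α-carbon (enolate geometry not defined) | [Li+].CC=C([O-])O/C(C(=O)OC)=C/[C@@H](C)CCC/C(C)=C/CC/C(C)=C/CC1(OCCO1)c1ccoc1 | intermediate (not isolated)
31 | (5E)-5-{(2S,6E,10E)-12-[2-(furan-3-yl)-1,3-dioxolan-2-yl]-2,6,10-trimethyldodeca-6,10-dien-1-ylidene}-4-hydroxy-3-methylfuran-2(5H)-one | CC1=C(O)/C(=C\[C@@H](C)CCC/C(C)=C/CC/C(C)=C/CC2(OCCO2)c2ccoc2)OC1=O | intermediate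
32 | (5E)-5-[(2S,6E,10E)-13-(furan-3-yl)-2,6,10-trimethyl-13-oxotrideca-6,10-dien-1-ylidene]-4-hydroxy-3-methylfuran-2(5H)-one | CC1=C(O)/C(=C\[C@@H](C)CCC/C(C)=C/CC/C(C)=C/CC(=O)c2ccoc2)OC1=O | target

**Step count**

Total step count: 19. Longest linear sequence: 16 steps (steps 1–8, 10–14 and 17–19).

**Steps most likely to fail**

1. Step 18 (key step). What may go wrong: abstraction of the vinylogous C7 hydrogen in competition with propanoate enolisation (erosion of C7 configuration and C5=C6 geometry), loss of methylketene from the ester enolate, or cleavage of the enol ester by the methoxide that is set free. Fallback: the C3 enolate is made by reduction and not by deprotonation, so that its position is fixed by a halogen and no strong base is present. The fallback sets out from diazo ester 25 and aldehyde 23 and comes back to the route at 31. Rh2(OAc)4-catalysed O–H insertion of 25 into 2-bromopropanoic acid (as in step 16) would give methyl 2-[bis(2,2,2-trifluoroethoxy)phosphoryl]-2-[(2-bromopropanoyl)oxy]acetate F1. Olefination of 23 with F1 under the conditions of step 17 would give methyl (2E,4S,8E,12E)-2-[(2-bromopropanoyl)oxy]-14-[2-(furan-3-yl)-1,3-dioxolan-2-yl]-4,8,12-trimethyltetradeca-2,8,12-trienoate F2. SmI2 (2.2 equiv, THF, −78 °C) would then reduce the C–Br bond to a Reformatsky-type samarium enolate that closes onto the methyl ester in the same 5-exo mode, and acidic work-up gives 31.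

2. Step 17. What may go wrong: poor geometric selectivity, because the preference for the isomer with the chain cis to the ester is inferred from α-alkyl and α-halo phosphonoacetates and an α-acyloxy group may weaken it. Fallback: the geometry is set with a phosphonate whose preference for this isomer is established, and the propanoyloxy group is brought in afterwards with retention. The fallback sets out from phosphonate 24 and aldehyde 23 and comes back at 29. Bromination of 24 at the phosphonate carbon (NaOBr, then SnCl2 to remove the second bromine) gives methyl 2-[bis(2,2,2-trifluoroethoxy)phosphoryl]-2-bromoacetate F3. Its low-temperature olefination with 23 (KOtBu, 18-crown-6, THF, −78 °C) should give methyl (2E,4S,8E,12E)-2-bromo-14-[2-(furan-3-yl)-1,3-dioxolan-2-yl]-4,8,12-trimethyltetradeca-2,8,12-trienoate F4. Ullmann-type vinylic C–O coupling of F4 with CuO2CEt (pyridine, 100 °C), a substitution that retains alkene geometry, exchanges bromine for propanoyloxy and gives 29.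

3. Step 12. What may go wrong: migration of the C15=C16 double bond into conjugation with the activated carbonyl before the ketal closes, or sluggish ketalisation of the electron-rich furyl ketone. Fallback: the dioxolane is made on a simple α-bromo ketone and the C16–C17 bond is formed by cross-coupling, so that no β,γ-unsaturated ketone meets acid. The fallback sets out from alkyne 11 and comes back at 21, replacing steps 7 to 12. Carboalumination and iodination of 11 as in step 4 give tert-butyl{[(2S,6E,10E)-11-iodo-2,6,10-trimethylundeca-6,10-dien-1-yl]oxy}diphenylsilane F5. Separately, purchased 1-(furan-3-yl)ethan-1-one is brominated with CuBr2 (EtOAc, reflux) to 2-bromo-1-(furan-3-yl)ethan-1-one F6. This is ketalised (ethylene glycol, TsOH, toluene, water removal) to 2-(bromomethyl)-2-(furan-3-yl)-1,3-dioxolane F7. Zinc insertion (Zn, LiCl, THF) then gives bromo{[2-(furan-3-yl)-1,3-dioxolan-2-yl]methyl}zinc F8, a β-alkoxy alkylzinc of the same type as the stable dioxolanylmethylzinc halides used in Negishi couplings. Coupling of F5 with F8 (Pd(PPh3)4, THF, 50 °C) gives 21. This shorter line is held in reserve because the ketal-bearing zinc reagent has less precedent and could lose alkoxide by β-elimination.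

**Further compounds**

F1 | step 18 | methyl 2-[bis(2,2,2-trifluoroethoxy)phosphoryl]-2-[(2-bromopropanoyl)oxy]acetate | CC(Br)C(=O)OC(C(=O)OC)P(=O)(OCC(F)(F)F)OCC(F)(F)F
F2 | step 18 | methyl (2E,4S,8E,12E)-2-[(2-bromopropanoyl)oxy]-14-[2-(furan-3-yl)-1,3-dioxolan-2-yl]-4,8,12-trimethyltetradeca-2,8,12-trienoate | CC(Br)C(=O)O/C(C(=O)OC)=C/[C@@H](C)CCC/C(C)=C/CC/C(C)=C/CC1(OCCO1)c1ccoc1
F3 | step 17 | methyl 2-[bis(2,2,2-trifluoroethoxy)phosphoryl]-2-bromoacetate | COC(=O)C(Br)P(=O)(OCC(F)(F)F)OCC(F)(F)F
F4 | step 17 | methyl (2E,4S,8E,12E)-2-bromo-14-[2-(furan-3-yl)-1,3-dioxolan-2-yl]-4,8,12-trimethyltetradeca-2,8,12-trienoate | Br/C(C(=O)OC)=C/[C@@H](C)CCC/C(C)=C/CC/C(C)=C/CC1(OCCO1)c1ccoc1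
F5 | step 12 | tert-butyl{[(2S,6E,10E)-11-iodo-2,6,10-trimethylundeca-6,10-dien-1-yl]oxy}diphenylsilane | CC(C)(C)[Si](OC[C@@H](C)CCC/C(C)=C/CC/C(C)=C/I)(c1ccccc1)c1ccccc1
F6 | step 12 | 2-bromo-1-(furan-3-yl)ethan-1-one | O=C(CBr)c1ccoc1
F7 | step 12 | 2-(bromomethyl)-2-(furan-3-yl)-1,3-dioxolane | BrCC1(OCCO1)c1ccoc1
F8 | step 12 | bromo{[2-(furan-3-yl)-1,3-dioxolan-2-yl]methyl}zinc | Br[Zn]CC1(OCCO1)c1ccoc1
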